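**Plan**

1. Numbering: C1 (propenyl CH3), C2=C3, C4 (oxane CH), O5, C6 (oxane CH), C7 (CHOH), C8=C9–C10=C11(Me), C12, C13 (CHMe), C14=C15(Me), C16=C17, C18 (lactone CH–O), C19, C20=C21, C22 (C=O), O23; C24 (CH2), C25 (CHOH) and C26 (CHMe) complete the oxane.
2. Retrosynthesis: C9–C10 is cut first (alkenylzinc plus alkenyl iodide), giving an oxane alkyne C1–C9 and an iodotriene lactone C10–C22. The latter is cut at C20=C21 (ring-closing metathesis), O23–C22 (acrylate), C18–C19 (allylboration), C16=C17 and C14=C15 (olefinations), C11–CH3 (carboalumination) and C12–C13 (enolate alkylation).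
3. In the oxane half, C9 and the C7 oxygen come off a C8 aldehyde and the ring is opened at O5–C6. The enabling feature: O5 on C4 reaches C6, the β-carbon of a C6=C7–C8(=O)S enoyl thioester, through the six-membered ring O5, C6, C24, C25, C26, C4, so the oxane is a hydroxy enoyl thioester that closes by 6-exo oxa-conjugate addition. The open chain is cut at C6=C7 (Wittig on a lactol), C24–C25 (Claisen) and C4–C26 (aldol).
4. Forward: the chain C1–C8 is built and the oxane closes in step 10; the lactone ring of the other half closes by metathesis in step 28; the halves are joined at C9–C10 in step 29 and desilylated.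
5. Stereochemistry: C4 and C26 from an Evans syn-aldol, C25 from 1,3-syn reduction, C6 from the phosphoric-acid-catalysed ring closure, C7 from L-proline aminoxylation, C13 from an Evans alkylation, C18 from a pinene-based allylboration. Alkene geometry comes from crotonaldehyde (C2=C3), hydrozirconation (C8=C9), carboalumination (C10=C11), Still–Gennari (C14=C15) and Horner–Wadsworth–Emmons (C16=C17) steps.

Key step: step 10

Assumption: (R)-TRIP is taken to be the acid enantiomer whose facial preference coincides with the 2,6-cis chair of 16; this is to be confirmed on a small scale, and the mirror-image acid is used in the same way if it proves to be the matched one.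

**Route**

Step 1
Reactants: 1 (4R)-4-benzyl-3-propanoyl-1,3-oxazolidin-2-one; 2 (E)-but-2-enal
Product: 4 (4R)-4-benzyl-3-[(2R,3S,4E)-3-hydroxy-2-methylhex-4-enoyl]-1,3-oxazolidin-2-one, via dibutylboron Z-enolate 3 (not isolated)
Conditions: Bu2BOTf, Et3N, CH2Cl2, 0 °C; then 2, −78 → 0 °C; H2O2, MeOH, aq. NaH2PO4/Na2HPO4 (pH 7)
Reagents that add atoms: none
Why: Evans syn-aldol in which the Z-boron enolate adds 1,2 to the enal through a Zimmerman–Traxler chair with the oxazolidinone dipole opposed, so the (R)-benzyl auxiliary should set C26 and C4 together (2R,3S, syn).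

Step 2
Reactants: 4
Product: 5 (2R,3S,4E)-3-hydroxy-N-methoxy-N,2-dimethylhex-4-enamide
Conditions: MeNH(OMe)·HCl, AlMe3, CH2Cl2, −15 → 0 °C
Reagents that add atoms: N,O-dimethylhydroxylamine hydrochloride, CNOC.Cl
Why: Weinreb transamidation by the aluminium amide, assisted by the free β-hydroxyl, should release the auxiliary without epimerising C26.

Step 3
Reactants: 5; 6 ethyl acetate
Product: 7 ethyl (4R,5S,6E)-5-hydroxy-4-methyl-3-oxooct-6-enoate
Conditions: LiN(i-Pr)2 (4 equiv), 6 (4 equiv), THF, −78 °C; then 5, −78 → −40 °C; AcOH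
Reagents that add atoms: none
Why: Claisen-type acylation of the ester enolate by the Weinreb amide forms C24–C25, the chelated tetrahedral adduct persisting until the quench so that no second addition occurs and the excess enolate only deprotonates the hydroxyl.

Step 4
Reactants: 7
Product: 8 ethyl (3R,4S,5S,6E)-3,5-dihydroxy-4-methyloct-6-enoate
Conditions: Et2BOMe, THF–MeOH (4:1), −78 °C; NaBH4; AcOH; MeOH co-evaporation
Reagents that add atoms: none
Why: Narasaka–Prasad reduction in which boron ties the C4 hydroxyl and the C25 ketone into a six-membered chelate and external hydride attacks axially, which should set C25 1,3-syn to C4.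

Step 5
Reactants: 8
Product: 9 (4R,5S,6S)-4-hydroxy-5-methyl-6-[(E)-prop-1-enyl]oxan-2-one
Conditions: p-TsOH·H2O (5 mol %), CH2Cl2, rt
Reagents that add atoms: none
Why: acid-catalysed lactonisation, in which only the C4 hydroxyl reaches the ester through a six-membered ring while the C25 hydroxyl could form only a β-lactone.

Step 6
Reactants: 9
Product: 10 (4R,5S,6S)-5-methyl-6-[(E)-prop-1-enyl]oxane-2,4-diol (lactol as both anomers)
Conditions: i-Bu2AlH (2.3 equiv), CH2Cl2, −78 °C; aq. potassium sodium tartrate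
Reagents that add atoms: none
Why: partial reduction of a δ-lactone with i-Bu2AlH stops at the lactol because the aluminium hemiacetal is stable at −78 °C, the first equivalent being taken up by the free hydroxyl.

Step 7
Reactants: 11 bromoacetyl bromide; 12 4-methylbenzenethiol
Product: 13 S-(4-methylphenyl) 2-bromoethanethioate
Conditions: pyridine, CH2Cl2, −20 → 0 °C
Reagents that add atoms: none
Why: S-acylation of the thiol by the acyl bromide, which at low temperature is far faster than displacement of the α-bromide.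

Step 8
Reactants: 13
Product: 15 S-(4-methylphenyl) 2-(triphenyl-λ5-phosphanylidene)ethanethioate, via phosphonium bromide 14 (not isolated)
Conditions: PPh3, toluene, rt; then aq. Na2CO3, CH2Cl2
Reagents that add atoms: triphenylphosphine, c1ccc(cc1)P(c1ccccc1)c1ccccc1
Why: SN2 quaternisation of the phosphine by the α-bromo thioester followed by carbonate deprotonation gives the carbonyl-stabilised Wittig ylide.

Step 9
Reactants: 10; 15
Product: 16 S-(4-methylphenyl) (2E,5R,6S,7S,8E)-5,7-dihydroxy-6-methyldeca-2,8-dienethioate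
Conditions: 15 (1.5 equiv), toluene, 50 °C
Reagents that add atoms: none
Why: Wittig olefination of the lactol through its open hydroxy aldehyde form with a stabilised ylide should give the E-alkene C6=C7, and an olefination is chosen because cross-metathesis on the corresponding 1,7-diene would instead close a cyclohexene.

Step 10
Reactants: 16
Product: 17 S-(4-methylphenyl) 2-[(2S,4R,5S,6S)-4-hydroxy-5-methyl-6-[(E)-prop-1-enyl]oxan-2-yl]ethanethioate
Conditions: (R)-TRIP [(R)-3,3'-bis(2,4,6-triisopropylphenyl)-1,1'-binaphthyl-2,2'-diyl hydrogen phosphate] (10 mol %), toluene, rt → 40 °C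
Reagents that add atoms: none
Why: The phosphoric acid hydrogen-bonds the thioester carbonyl through P–OH and the C4 hydroxyl through P=O, the hydroxyl oxygen adds to C6 of the E-enoyl thioester and the thioester enol is then protonated at C7. The closest known reaction is the Brønsted-acid-catalysed intramolecular oxa-Michael addition of hydroxy enoyl thioesters, which has a chiral phosphoric acid version. The oxane ring (O5, C6, C24, C25, C26, C4) closes 6-exo-trig through a chair. The new stereocentre C6 is controlled by the catalyst, chosen so that its preferred alkene face is the one that places the C6 side chain equatorial and cis to the equatorial C4 propenyl group; the substrate alone is expected to give only a modest bias because this chair carries the C26 methyl and the C25 hydroxyl axial. The step needs selectivity between the two hydroxyls and against acyl transfer: the C25 hydroxyl could reach C6 only through a four-membered ring, and the E geometry of C6=C7 keeps both hydroxyls away from the thioester carbonyl, so no protecting group is needed.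

Step 11
Reactants: 17
Product: 18 2-[(2S,4R,5S,6S)-4-hydroxy-5-methyl-6-[(E)-prop-1-enyl]oxan-2-yl]acetaldehyde
Conditions: i-Bu2AlH (2.2 equiv), CH2Cl2, −78 °C; aq. potassium sodium tartrate
Reagents that add atoms: none
Why: i-Bu2AlH reduction of an aryl thioester stops at the aldehyde because the hemithioacetal aluminate survives at −78 °C and collapses only on work-up.

Step 12
Reactants: 18
Product: 20 (2S,3S,4R,6S)-6-[(1S)-2-hydroxy-1-(phenylaminooxy)ethyl]-3-methyl-2-[(E)-prop-1-enyl]oxan-4-ol, via anilinooxy aldehyde 19 (not isolated)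
Conditions: PhNO (1.1 equiv), L-proline (30 mol %), DMSO, rt; then NaBH4, MeOH, 0 °C
Reagents that add atoms: nitrosobenzene, O=Nc1ccccc1
Why: proline-catalysed α-aminoxylation in which the E-enamine of 18 attacks the oxygen of nitrosobenzene held by the carboxylic acid on one face, so L-proline should set C7 by catalyst control, and NaBH4 traps the labile aldehyde at once.

Step 13
Reactants: 20
Product: 21 (1S)-1-[(2S,4R,5S,6S)-4-hydroxy-5-methyl-6-[(E)-prop-1-enyl]oxan-2-yl]ethane-1,2-diol
Conditions: Zn, AcOH, EtOH, rt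
Reagents that add atoms: none
Why: reductive N–O cleavage by zinc in acetic acid is a standard unmasking of anilinooxy alcohols and should leave the alkene and the oxane untouched.

Step 14
Reactants: 21
Product: 22 (2S,3R,4R,6S)-6-[(1S)-1,2-bis(triethylsilyloxy)ethyl]-3-methyl-2-[(E)-prop-1-enyl]-4-(triethylsilyloxy)oxane
Conditions: Et3SiOTf, 2,6-lutidine, CH2Cl2, −78 → 0 °C
Reagents that add atoms: triethylsilyl trifluoromethanesulfonate, CC[Si](CC)(CC)OS(=O)(=O)C(F)(F)F
Why: silylation of all three hydroxyls with a silyl triflate and a hindered base, the triflate being reactive enough for the axial C25 hydroxyl.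

Step 15
Reactants: 22
Product: 23 (2R)-2-[(2S,4R,5R,6S)-5-methyl-6-[(E)-prop-1-enyl]-4-(triethylsilyloxy)oxan-2-yl]-2-(triethylsilyloxy)acetaldehyde
Conditions: (COCl)2, DMSO, CH2Cl2, −78 → −40 °C; i-Pr2NEt, −78 → 0 °C
Reagents that add atoms: none
Why: Swern oxidation applied directly to the silyl ether, in which chlorodimethylsulfonium chloride attacks only the unhindered primary triethylsilyl ether, the silyl group leaves as chlorosilane and the alkoxysulfonium ylide collapses to the C8 aldehyde.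

Step 16
Reactants: 23
Product: 24 (2S,3R,4R,6S)-3-methyl-2-[(E)-prop-1-enyl]-4-(triethylsilyloxy)-6-[(1S)-1-(triethylsilyloxy)prop-2-ynyl]oxane
Conditions: dimethyl (1-diazo-2-oxopropyl)phosphonate, K2CO3, MeOH, 0 °C → rt
Reagents that add atoms: dimethyl (1-diazo-2-oxopropyl)phosphonate, COP(=O)(OC)C(=[N+]=[N-])C(C)=O
Why: Ohira–Bestmann homologation (Seyferth–Gilbert type), in which the diazomethylphosphonate anion adds to the aldehyde and the alkylidene carbene rearranges to the C8≡C9 alkyne under conditions mild enough for an α-silyloxy aldehyde.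

Step 17
Reactants: 25 (4S)-4-benzyl-3-propanoyl-1,3-oxazolidin-2-one; 26 3-bromoprop-1-yne
Product: 28 (4S)-4-benzyl-3-[(2R)-2-methylpent-4-ynoyl]-1,3-oxazolidin-2-one, via sodium Z-enolate 27 (not isolated)
Conditions: NaN(SiMe3)2, THF, −78 °C; then 26, −78 → −40 °C
Reagents that add atoms: none
Why: Evans alkylation in which the chelated sodium Z-enolate is alkylated by the propargylic bromide on the face opposite the (S)-benzyl group, which should set C13.

Step 18
Reactants: 28
Product: 29 (2R)-2-methylpent-4-yn-1-ol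
Conditions: LiBH4, MeOH (1 equiv), Et2O, 0 °C
Reagents that add atoms: none
Why: reductive removal of the auxiliary with LiBH4, which attacks the exocyclic imide carbonyl and returns the oxazolidinone.

Step 19
Reactants: 29
Product: 31 (2R,4E)-5-iodo-2,4-dimethylpent-4-en-1-ol, via alkenyldimethylalane 30 (not isolated)
Conditions: AlMe3 (3 equiv), Cp2ZrCl2 (0.25 equiv), CH2Cl2, 0 °C → rt; then I2, THF, −30 → 0 °C
Reagents that add atoms: trimethylaluminium, C[Al](C)C; iodine, II
Why: zirconium-catalysed carboalumination (Negishi) of the terminal alkyne adds methyl and aluminium syn with the metal on the terminal carbon, and iodinolysis with retention gives the E-alkenyl iodide C10=C11, the hydroxyl being carried as its aluminium alkoxide.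

Step 20
Reactants: 31
Product: 32 (2R,4E)-5-iodo-2,4-dimethylpent-4-enal
Conditions: Dess–Martin periodinane, NaHCO3, CH2Cl2, 0 °C → rt
Reagents that add atoms: none
Why: Dess–Martin oxidation under buffered, non-basic conditions should keep the α-stereocentre C13 from epimerising, and the aldehyde is used crude.

Step 21
Reactants: 32; 33 ethyl 2-[bis(2,2,2-trifluoroethoxy)phosphoryl]propanoate
Product: 34 ethyl (2Z,4R,6E)-7-iodo-2,4,6-trimethylhepta-2,6-dienoate
Conditions: KN(SiMe3)2, 18-crown-6, THF, −78 °C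
Reagents that add atoms: none
Why: Still–Gennari olefination, in which the trifluoroethyl phosphonate with a dissociated potassium counter-ion eliminates rapidly from the kinetic adduct and should give the Z-trisubstituted enoate C14=C15.

Step 22
Reactants: 34
Product: 35 (2Z,4R,6E)-7-iodo-2,4,6-trimethylhepta-2,6-dien-1-ol
Conditions: i-Bu2AlH (2.2 equiv), CH2Cl2, −78 °C
Reagents that add atoms: none
Why: 1,2-reduction of the enoate by i-Bu2AlH to the allylic alcohol, which leaves the alkenyl iodide and both alkene geometries unchanged.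

Step 23
Reactants: 35
Product: 36 (2Z,4R,6E)-7-iodo-2,4,6-trimethylhepta-2,6-dienal
Conditions: MnO2, CH2Cl2, rt
Reagents that add atoms: none
Why: allylic oxidation with MnO2 is neutral and should not isomerise the Z-enal.

Step 24
Reactants: 36; 37 diethyl {2-[methoxy(methyl)amino]-2-oxoethyl}phosphonate
Product: 38 (2E,4Z,6R,8E)-9-iodo-N-methoxy-N,4,6,8-tetramethylnona-2,4,8-trienamide
Conditions: LiCl, DBU, MeCN, 0 °C → rt
Reagents that add atoms: none
Why: Horner–Wadsworth–Emmons olefination under Masamune–Roush conditions should give the E-alkene C16=C17 without a strong base that could isomerise the Z-enal.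

Step 25
Reactants: 38
Product: 39 (2E,4Z,6R,8E)-9-iodo-4,6,8-trimethylnona-2,4,8-trienal
Conditions: i-Bu2AlH (1.2 equiv), THF, −78 °C
Reagents that add atoms: none
Why: i-Bu2AlH reduction of a Weinreb amide stops at the aldehyde through the chelated aluminium adduct, giving the dienal with C18 as the carbonyl carbon.

Step 26
Reactants: 39; 40 allylmagnesium bromide
Product: 41 (4S,5E,7Z,9R,11E)-12-iodo-7,9,11-trimethyldodeca-1,5,7,11-tetraen-4-ol
Conditions: (−)-Ipc2BOMe, 40, Et2O, 0 °C → rt; then 39, −78 °C; NaOH, H2O2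
Reagents that add atoms: none
Why: Brown allylboration, in which the allylborane made from the (+)-α-pinene-derived B-methoxydiisopinocampheylborane adds through a chair transition state to the Si face of the enal and should set C18 (S) by reagent control.

Step 27
Reactants: 41; 42 prop-2-enoyl chloride
Product: 43 (4S,5E,7Z,9R,11E)-12-iodo-7,9,11-trimethyldodeca-1,5,7,11-tetraen-4-yl prop-2-enoate
Conditions: i-Pr2NEt, DMAP (cat.), CH2Cl2, −78 → 0 °C
Reagents that add atoms: none
Why: DMAP-catalysed acylation of the secondary allylic alcohol by the acid chloride.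

Step 28
Reactants: 43
Product: 44 (6S)-6-[(1E,3Z,5R,7E)-8-iodo-3,5,7-trimethylocta-1,3,7-trienyl]-5,6-dihydro-2H-pyran-2-one
Conditions: second-generation Grubbs catalyst RuCl2(=CHPh)(H2IMes)(PCy3) (5 mol %), CH2Cl2 (5 mM), 40 °C
Reagents that add atoms: none
Why: ring-closing metathesis, in which the ruthenium carbene forms at the terminal alkene and closes the six-membered ring onto the acrylate (C20=C21), the conjugated and trisubstituted alkenes and the alkenyl iodide being hindered or able to give only strained rings.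

Step 29
Reactants: 24; 44
Product: 47 (6S)-6-[(1E,3Z,5R,7E,9E,11S)-3,5,7-trimethyl-11-[(2S,4R,5R,6S)-5-methyl-6-[(E)-prop-1-enyl]-4-(triethylsilyloxy)oxan-2-yl]-11-(triethylsilyloxy)undeca-1,3,7,9-tetraenyl]-5,6-dihydro-2H-pyran-2-one, via alkenylzirconocene chloride 45 (not isolated), via alkenylzinc chloride 46 (not isolated)
Conditions: 24, Cp2Zr(H)Cl, THF, rt; ZnCl2, THF, 0 °C; then 44, Pd(PPh3)4 (5 mol %), rt
Reagents that add atoms: none
Why: hydrozirconation of the terminal alkyne places the metal on C9 by syn addition, and transmetalation to zinc followed by Negishi coupling with the alkenyl iodide on zerovalent palladium should join C9–C10 with retention at both alkenes under neutral conditions that the lactone tolerates.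

Step 30
Reactants: 47
Product: 48 (6S)-6-[(1E,3Z,5R,7E,9E,11S)-11-hydroxy-11-[(2S,4R,5S,6S)-4-hydroxy-5-methyl-6-[(E)-prop-1-enyl]oxan-2-yl]-3,5,7-trimethylundeca-1,3,7,9-tetraenyl]-5,6-dihydro-2H-pyran-2-one
Conditions: HF·pyridine, pyridine, THF, 0 °C → rt
Reagents that add atoms: none
Why: fluoride desilylation with buffered HF·pyridine removes both triethylsilyl ethers without base, so the unsaturated lactone and the dienyl carbinol should survive.

**Compound list**

1 | (4R)-4-benzyl-3-propanoyl-1,3-oxazolidin-2-one | CCC(=O)N1[C@H](Cc2ccccc2)COC1=O | starting material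
2 | (E)-but-2-enal | C/C=C/C=O | starting material
3 | (4R)-4-benzyl-3-[(1Z)-1-(dibutylboranyloxy)prop-1-enyl]-1,3-oxazolidin-2-one | C/C=C(\OB(CCCC)CCCC)N1[C@H](Cc2ccccc2)COC1=O | intermediate
4 | (4R)-4-benzyl-3-[(2R,3S,4E)-3-hydroxy-2-methylhex-4-enoyl]-1,3-oxazolidin-2-one | C/C=C/[C@H](O)[C@@H](C)C(=O)N1[C@H](Cc2ccccc2)COC1=O | intermediate
5 | (2R,3S,4E)-3-hydroxy-N-methoxy-N,2-dimethylhex-4-enamide | C/C=C/[C@H](O)[C@@H](C)C(=O)N(C)OC | intermediate
6 | ethyl acetate | CCOC(C)=O | starting material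
7 | ethyl (4R,5S,6E)-5-hydroxy-4-methyl-3-oxooct-6-enoate | C/C=C/[C@H](O)[C@@H](C)C(=O)CC(=O)OCC | intermediate
8 | ethyl (3R,4S,5S,6E)-3,5-dihydroxy-4-methyloct-6-enoate | C/C=C/[C@H](O)[C@@H](C)[C@H](O)CC(=O)OCC | intermediate
9 | (4R,5S,6S)-4-hydroxy-5-methyl-6-[(E)-prop-1-enyl]oxan-2-one | C/C=C/[C@@H]1OC(=O)C[C@@H](O)[C@@H]1C | intermediate
10 | (4R,5S,6S)-5-methyl-6-[(E)-prop-1-enyl]oxane-2,4-diol (both anomers) | C/C=C/[C@@H]1OC(O)C[C@@H](O)[C@@H]1C | intermediate
11 | bromoacetyl bromide | BrCC(Br)=O | starting material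
12 | 4-methylbenzenethiol | Cc1ccc(S)cc1 | starting material
13 | S-(4-methylphenyl) 2-bromoethanethioate | Cc1ccc(SC(=O)CBr)cc1 | intermediate
14 | {2-[(4-methylphenyl)sulfanyl]-2-oxoethyl}triphenylphosphonium bromide | Cc1ccc(SC(=O)C[P+](c2ccccc2)(c2ccccc2)c2ccccc2)cc1.[Br-] | intermediate
15 | S-(4-methylphenyl) 2-(triphenyl-λ5-phosphanylidene)ethanethioate | Cc1ccc(SC(=O)C=P(c2ccccc2)(c2ccccc2)c2ccccc2)cc1 | intermediate
16 | S-(4-methylphenyl) (2E,5R,6S,7S,8E)-5,7-dihydroxy-6-methyldeca-2,8-dienethioate | C/C=C/[C@H](O)[C@@H](C)[C@H](O)C/C=C/C(=O)Sc1ccc(C)cc1 | intermediate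
17 | S-(4-methylphenyl) 2-[(2S,4R,5S,6S)-4-hydroxy-5-methyl-6-[(E)-prop-1-enyl]oxan-2-yl]ethanethioate | C/C=C/[C@@H]1O[C@H](CC(=O)Sc2ccc(C)cc2)C[C@@H](O)[C@@H]1C | intermediate
18 | 2-[(2S,4R,5S,6S)-4-hydroxy-5-methyl-6-[(E)-prop-1-enyl]oxan-2-yl]acetaldehyde | C/C=C/[C@@H]1O[C@H](CC=O)C[C@@H](O)[C@@H]1C | intermediate
19 | (2R)-2-[(2S,4R,5S,6S)-4-hydroxy-5-methyl-6-[(E)-prop-1-enyl]oxan-2-yl]-2-(phenylaminooxy)acetaldehyde | C/C=C/[C@@H]1O[C@H]([C@@H](ONc2ccccc2)C=O)C[C@@H](O)[C@@H]1C | intermediate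
20 | (2S,3S,4R,6S)-6-[(1S)-2-hydroxy-1-(phenylaminooxy)ethyl]-3-methyl-2-[(E)-prop-1-enyl]oxan-4-ol | C/C=C/[C@@H]1O[C@H]([C@@H](ONc2ccccc2)CO)C[C@@H](O)[C@@H]1C | intermediate
21 | (1S)-1-[(2S,4R,5S,6S)-4-hydroxy-5-methyl-6-[(E)-prop-1-enyl]oxan-2-yl]ethane-1,2-diol | C/C=C/[C@@H]1O[C@H]([C@@H](O)CO)C[C@@H](O)[C@@H]1C | intermediate
22 | (2S,3R,4R,6S)-6-[(1S)-1,2-bis(triethylsilyloxy)ethyl]-3-methyl-2-[(E)-prop-1-enyl]-4-(triethylsilyloxy)oxane | C/C=C/[C@@H]1O[C@H]([C@@H](O[Si](CC)(CC)CC)CO[Si](CC)(CC)CC)C[C@@H](O[Si](CC)(CC)CC)[C@@H]1C | intermediate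
23 | (2R)-2-[(2S,4R,5R,6S)-5-methyl-6-[(E)-prop-1-enyl]-4-(triethylsilyloxy)oxan-2-yl]-2-(triethylsilyloxy)acetaldehyde | C/C=C/[C@@H]1O[C@H]([C@@H](O[Si](CC)(CC)CC)C=O)C[C@@H](O[Si](CC)(CC)CC)[C@@H]1C | intermediate
24 | (2S,3R,4R,6S)-3-methyl-2-[(E)-prop-1-enyl]-4-(triethylsilyloxy)-6-[(1S)-1-(triethylsilyloxy)prop-2-ynyl]oxane | C/C=C/[C@@H]1O[C@H]([C@@H](O[Si](CC)(CC)CC)C#C)C[C@@H](O[Si](CC)(CC)CC)[C@@H]1C | intermediate
25 | (4S)-4-benzyl-3-propanoyl-1,3-oxazolidin-2-one | CCC(=O)N1[C@@H](Cc2ccccc2)COC1=O | starting material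
26 | 3-bromoprop-1-yne | C#CCBr | starting material
27 | sodium Z-enolate of 25 | C/C=C(\O[Na])N1[C@@H](Cc2ccccc2)COC1=O | intermediate
28 | (4S)-4-benzyl-3-[(2R)-2-methylpent-4-ynoyl]-1,3-oxazolidin-2-one | C#CC[C@@H](C)C(=O)N1[C@@H](Cc2ccccc2)COC1=O | intermediate
29 | (2R)-2-methylpent-4-yn-1-ol | C#CC[C@@H](C)CO | intermediate
30 | [(1E,4R)-5-(dimethylalumanyloxy)-2,4-dimethylpent-1-enyl]dimethylalumane | C[Al](C)/C=C(\C)C[C@@H](C)CO[Al](C)C | intermediate
31 | (2R,4E)-5-iodo-2,4-dimethylpent-4-en-1-ol | I/C=C(\C)C[C@@H](C)CO | intermediate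
32 | (2R,4E)-5-iodo-2,4-dimethylpent-4-enal | I/C=C(\C)C[C@@H](C)C=O | intermediate
33 | ethyl 2-[bis(2,2,2-trifluoroethoxy)phosphoryl]propanoate | CCOC(=O)C(C)P(=O)(OCC(F)(F)F)OCC(F)(F)F | starting material
34 | ethyl (2Z,4R,6E)-7-iodo-2,4,6-trimethylhepta-2,6-dienoate | I/C=C(\C)C[C@@H](C)/C=C(C)\C(=O)OCC | intermediate
35 | (2Z,4R,6E)-7-iodo-2,4,6-trimethylhepta-2,6-dien-1-ol | I/C=C(\C)C[C@@H](C)/C=C(C)\CO | intermediate
36 | (2Z,4R,6E)-7-iodo-2,4,6-trimethylhepta-2,6-dienal | I/C=C(\C)C[C@@H](C)/C=C(C)\C=O | intermediate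
37 | diethyl {2-[methoxy(methyl)amino]-2-oxoethyl}phosphonate | CCOP(=O)(CC(=O)N(C)OC)OCC | starting material
38 | (2E,4Z,6R,8E)-9-iodo-N-methoxy-N,4,6,8-tetramethylnona-2,4,8-trienamide | I/C=C(\C)C[C@@H](C)/C=C(C)\C=C\C(=O)N(C)OC | intermediate
39 | (2E,4Z,6R,8E)-9-iodo-4,6,8-trimethylnona-2,4,8-trienal | I/C=C(\C)C[C@@H](C)/C=C(C)\C=C\C=O | intermediate
40 | allylmagnesium bromide | C=CC[Mg]Br | starting material
41 | (4S,5E,7Z,9R,11E)-12-iodo-7,9,11-trimethyldodeca-1,5,7,11-tetraen-4-ol | I/C=C(\C)C[C@@H](C)/C=C(C)\C=C\[C@@H](O)CC=C | intermediate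
42 | prop-2-enoyl chloride | C=CC(Cl)=O | starting material
43 | (4S,5E,7Z,9R,11E)-12-iodo-7,9,11-trimethyldodeca-1,5,7,11-tetraen-4-yl prop-2-enoate | I/C=C(\C)C[C@@H](C)/C=C(C)\C=C\[C@@H](OC(=O)C=C)CC=C | intermediate
44 | (6S)-6-[(1E,3Z,5R,7E)-8-iodo-3,5,7-trimethylocta-1,3,7-trienyl]-5,6-dihydro-2H-pyran-2-one | I/C=C(\C)C[C@@H](C)/C=C(C)\C=C\[C@@H]1CC=CC(=O)O1 | intermediate
45 | (E)-alkenylzirconocene chloride from 24 (Cp2ZrCl on C9) | C/C=C/[C@@H]1O[C@H]([C@@H](O[Si](CC)(CC)CC)/C=C/[Zr](Cl)(C2C=CC=C2)C2C=CC=C2)C[C@@H](O[Si](CC)(CC)CC)[C@@H]1C | intermediate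
46 | (E)-alkenylzinc chloride from 24 (ZnCl on C9) | C/C=C/[C@@H]1O[C@H]([C@@H](O[Si](CC)(CC)CC)/C=C/[Zn]Cl)C[C@@H](O[Si](CC)(CC)CC)[C@@H]1C | intermediate
47 | (6S)-6-[(1E,3Z,5R,7E,9E,11S)-3,5,7-trimethyl-11-[(2S,4R,5R,6S)-5-methyl-6-[(E)-prop-1-enyl]-4-(triethylsilyloxy)oxan-2-yl]-11-(triethylsilyloxy)undeca-1,3,7,9-tetraenyl]-5,6-dihydro-2H-pyran-2-one | C/C=C/[C@@H]1O[C@H]([C@@H](O[Si](CC)(CC)CC)/C=C/C=C(\C)C[C@@H](C)/C=C(C)\C=C\[C@@H]2CC=CC(=O)O2)C[C@@H](O[Si](CC)(CC)CC)[C@@H]1C | intermediate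
48 | (6S)-6-[(1E,3Z,5R,7E,9E,11S)-11-hydroxy-11-[(2S,4R,5S,6S)-4-hydroxy-5-methyl-6-[(E)-prop-1-enyl]oxan-2-yl]-3,5,7-trimethylundeca-1,3,7,9-tetraenyl]-5,6-dihydro-2H-pyran-2-one | C/C=C/[C@@H]1O[C@H]([C@@H](O)/C=C/C=C(\C)C[C@@H](C)/C=C(C)\C=C\[C@@H]2CC=CC(=O)O2)C[C@@H](O)[C@@H]1C | target

**Summary**

Total step count: 30 (oxane half 14 steps, ylide 2, iodotriene lactone 12, union and deprotection 2).
Longest linear sequence: 16 steps (steps 1–6, 9–16, 29, 30).

**Steps most likely to fail**

Step 10. The ring closure may show poor facial selectivity at C6 if the preferences of catalyst and substrate do not coincide, or it may stall if the diol ties up the acid unproductively. The fallback keeps the O5–C6 oxa-Michael disconnection but moves it to an oxoester under thermodynamic control, and sets out from lactol 10. Condensation of 10 with methyl (triphenyl-λ5-phosphanylidene)acetate in toluene should give methyl (2E,5R,6S,7S,8E)-5,7-dihydroxy-6-methyldeca-2,8-dienoate F1. Catalytic KOt-Bu in THF at 0 °C then lets the C4 alkoxide add and re-eliminate until the diequatorial 2,6-cis ester, methyl 2-[(2S,4R,5S,6S)-4-hydroxy-5-methyl-6-[(E)-prop-1-enyl]oxan-2-yl]acetate F2, predominates. Reduction of F2 with i-Bu2AlH at −78 °C returns to the route at aldehyde 18.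

Step 12. The enamine of this β-alkoxy aldehyde may expel the ring oxygen (retro-oxa-Michael opening of the oxane), or the neighbouring C6 centre may erode catalyst control at C7. The fallback replaces enamine catalysis by auxiliary-controlled enolate hydroxylation and sets out from aldehyde 18. Oxidation with NaClO2, NaH2PO4 and 2-methylbut-2-ene should give 2-[(2S,4R,5S,6S)-4-hydroxy-5-methyl-6-[(E)-prop-1-enyl]oxan-2-yl]acetic acid F3. Its mixed pivalic anhydride (pivaloyl chloride, Et3N) is treated with LiCl and (R)-4-benzyl-1,3-oxazolidin-2-one, the auxiliary recovered in step 2, to give (4R)-4-benzyl-3-{2-[(2S,4R,5S,6S)-4-hydroxy-5-methyl-6-[(E)-prop-1-enyl]oxan-2-yl]acetyl}-1,3-oxazolidin-2-one F4. NaN(SiMe3)2 (2.2 equiv) and 2-(benzenesulfonyl)-3-phenyloxaziridine at −78 °C should hydroxylate the sodium enolate on the face away from the benzyl group to give (4R)-4-benzyl-3-{(2R)-2-hydroxy-2-[(2S,4R,5S,6S)-4-hydroxy-5-methyl-6-[(E)-prop-1-enyl]oxan-2-yl]acetyl}-1,3-oxazolidin-2-one F5. LiBH4 reduces F5 and returns to the route at triol 21.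

Step 29. The alkenylzirconium may be protonated before transmetalation, residual hydride may attack the lactone, or slow coupling of the hindered partners may allow homocoupling. The fallback isolates a tin reagent instead and sets out from alkyne 24. Hydrostannation with Bu3SnH and catalytic PdCl2(PPh3)2 in THF should give tributyl[(1E,3S)-3-[(2S,4R,5R,6S)-5-methyl-6-[(E)-prop-1-enyl]-4-(triethylsilyloxy)oxan-2-yl]-3-(triethylsilyloxy)prop-1-enyl]stannane F6. Stille coupling of F6 with iodide 44 (Pd2(dba)3, AsPh3, DMF, rt) returns to the route at 47.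

**Further compounds**

F1 | step 10 | methyl (2E,5R,6S,7S,8E)-5,7-dihydroxy-6-methyldeca-2,8-dienoate | C/C=C/[C@H](O)[C@@H](C)[C@H](O)C/C=C/C(=O)OC
F2 | step 10 | methyl 2-[(2S,4R,5S,6S)-4-hydroxy-5-methyl-6-[(E)-prop-1-enyl]oxan-2-yl]acetate | C/C=C/[C@@H]1O[C@H](CC(=O)OC)C[C@@H](O)[C@@H]1C
F3 | step 12 | 2-[(2S,4R,5S,6S)-4-hydroxy-5-methyl-6-[(E)-prop-1-enyl]oxan-2-yl]acetic acid | C/C=C/[C@@H]1O[C@H](CC(=O)O)C[C@@H](O)[C@@H]1C
F4 | step 12 | (4R)-4-benzyl-3-{2-[(2S,4R,5S,6S)-4-hydroxy-5-methyl-6-[(E)-prop-1-enyl]oxan-2-yl]acetyl}-1,3-oxazolidin-2-one | C/C=C/[C@@H]1O[C@H](CC(=O)N2[C@H](Cc3ccccc3)COC2=O)C[C@@H](O)[C@@H]1C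
F5 | step 12 | (4R)-4-benzyl-3-{(2R)-2-hydroxy-2-[(2S,4R,5S,6S)-4-hydroxy-5-methyl-6-[(E)-prop-1-enyl]oxan-2-yl]acetyl}-1,3-oxazolidin-2-one | C/C=C/[C@@H]1O[C@H]([C@@H](O)C(=O)N2[C@H](Cc3ccccc3)COC2=O)C[C@@H](O)[C@@H]1C
F6 | step 29 | tributyl[(1E,3S)-3-[(2S,4R,5R,6S)-5-methyl-6-[(E)-prop-1-enyl]-4-(triethylsilyloxy)oxan-2-yl]-3-(triethylsilyloxy)prop-1-enyl]stannane | C/C=C/[C@@H]1O[C@H]([C@@H](O[Si](CC)(CC)CC)/C=C/[Sn](CCCC)(CCCC)CCCC)C[C@@H](O[Si](CC)(CC)CC)[C@@H]1C
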